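(The numbers in the tables stem from a simulated flask on assumed constants; the scatter is artificial.)

Compare two slopes on one flask. Here is what stands on the bench and what is asked.

| flask | starting material | partner | free catalyst | time |
|---|---|---|---|---|
| Sunday's | 50.0 mM | 55.0 mM | 1.00 mM |  |
| Monday's | 20.0 mM | 25.0 mM | 1.00 mM |  |
| Friday's | 50.0 mM | 55.0 mM | 2.00 mM |  |
| Saturday's | 50.0 mM | 110 mM | 1.00 mM |  |
| Thursday's | 17.0 mM | 110 mM | 1.00 mM | 100 min |

- Sunday's run (time / min: [product] / mM): 4.0: 1.7; 6.8: 3.0; 12: 4.4; 20: 7.2; 34: 10.6; 58: 14.0; 100: 18.3
- Monday's run (time / min: [product] / mM): 4.0: 0.4; 6.8: 0.5; 12: 0.6; 20: 1.9; 34: 2.9; 58: 3.7; 100: 5.2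
- Friday's run (time / min: [product] / mM): 4.0: 3.2; 6.8: 5.3; 12: 8.4; 20: 12.6; 34: 17.8; 58: 23.2; 100: 28.0
- Saturday's run (time / min: [product] / mM): 4.0: 2.9; 6.8: 4.3; 12: 7.7; 20: 11.3; 34: 17.2; 58: 23.0; 100: 30.2

(scatter of a reading: 0.3 mM)

- order of the initial rate in [free catalyst], near the charge of the Sunday's run, the rate being that where two percent of its starting material are product
- order of the initial rate in [partner], near the charge of the Sunday's run, the rate being that where two percent of its starting material are product
- product in the Thursday's run at 100 min, as a share of the starting material charged
- which of these the readings show (the product binds the second partner / nothing beyond the main steps / the product ties up the catalyst / the substrate kills the catalyst)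

- Overall: starting material + partner -> product, with free catalyst as catalyst.
- Constant volume, constant temperature.
- Bound and free are read together.
- "The second partner" is partner.
- An order is taken over about fifteen percent of the charge, up and down.

**Why take logs of Saturday's readings?** Saturday's flask has partner at 110 mM against 50.0 mM of starting material. I treat it as a first-order decay (pseudo-first-order), so ln(c0/c) of the starting material should climb straight, and its slope is the inverse time constant.

**Is Saturday's line straight?** No. Over the first 12 min the slope reads 0.0139 min⁻¹, and from 34 min to 100 min it reads 0.00765 min⁻¹, which is lower. The midpoints of those windows lie 61.0 min apart, so the slope decays at 0.00984 min⁻¹. That figure also holds the partner's fall, to 79.8 mM by the last reading.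

**Could product be the brake?** Compare Friday with Sunday. Friday's flask, with twice the catalyst, held 17.8 mM of product at 34 min, while Sunday's held 18.3 mM at 100 min. Scaled to Sunday's catalyst charge, Friday's clock reads 68.0 min against Sunday's 100 min, so Friday needed less scaled time for about the same product. I read that as activity lost with the clock rather than with the product made.

**Then what kills the catalyst?** My call is starting material, with a loss rate proportional to its concentration; these runs test that poorly. Dividing Saturday's decay by its mean c(starting material), 34.6 mM, gives 0.284 M⁻¹ min⁻¹, the kill coefficient: catalyst loss rate per unit of c(starting material).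

**And Thursday's flask?** It has Saturday's partner and catalyst charges, so I push Saturday's early slope back to zero time: 0.0148 min⁻¹. Partner there can lose at most 17.0 mM. Without a kill, mean c(starting material) over 100 min is 8.88 mM, so the kill rate is 0.00252 min⁻¹. That leaves 88.4 min of working time, and my figure is 72.9%.

The forecast says 67%, lower than mine, with orders 0.95 in free catalyst and 0.7 in partner, and names the substrate kills the catalyst: “So the loss follows time, not product”.

The flask gives 71.3% on Thursday, orders 1.0 and 0.85, and the substrate kills the catalyst.

    free catalyst + partner ⇌ catalyst-reagent complex, settled at all times (4.430 M⁻¹)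
    catalyst-reagent complex + starting material → product + free catalyst (44.94 M⁻¹ min⁻¹)
    free catalyst + starting material → spent catalyst + starting material (0.2994 M⁻¹ min⁻¹)

The fit in which the product binds the partner leaves a root-mean-square residual of 2.4 scatter units. At Thursday's mean c(starting material), the kill coefficient gives a catalyst time constant of 397 min, longer than the 100 min asked. On Monday's flask, the rate 0.077 mM min⁻¹, read where 1.00 mM of product has formed, over the starting material remaining there gives a slope 0.00404 min⁻¹. The kill coefficient, at a mean of 15.0 mM on the way to half, gives 0.00426 min⁻¹, which puts half conversion at 308 min. Monday's half time stands at 410 min.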